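**Retrosynthetic overview**
1. Target ⇐ phenol deacetylation ⇐ α‑face epoxidation of C8=C9 ⇐ aroylation of the 4β,6β‑diol 18 ⇐ C6 epimerisation of the 4β,6α‑diol 17 (proposed new photochemical hydrogen‑atom‑transfer step).
2. 17 ⇐ isopropylcerium addition to the trans‑fused hydroazulenone 15 (sets C4) ⇐ Rh‑catalysed intramolecular hydroacylation of aldehyde 14 (five‑membered ring, formed second, C3–C4 bond).
3. 14 ⇐ ring‑closing metathesis of triene 12 (seven‑membered ring, formed first, C8=C9).
4. 12 ⇐ acid 10 ⇐ dianionic Ireland–Claisen rearrangement of allylic β‑hydroxy ester 8 (C1–C5 bond; quaternary C1 and C5 relayed from the C6 carbinol).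
5. 8 ⇐ ethyl (R)‑4‑chloro‑3‑hydroxybutanoate + isopropenyl Grignard, and (E)‑3‑methylhexa‑2,5‑dien‑1‑ol from pent‑1‑en‑4‑yne.

Assumption: the SMILES is taken literally as (1R,4R,5S,6R,8R,9S) in daucane numbering (C1 angular‑methyl carbon, C2/C3 ring CH2, C4 isopropyl carbinol, C5 ring‑fusion CH, C6 ester carbon, C7 CH2, C8/C9 epoxide carbons, C10 CH2; β = face of the angular methyl), i.e. the 6β‑acyloxy series with the ester cis to the angular methyl and the 4‑OH.

**Step 1**
Reactants: 1 pent-1-en-4-yne
Product: 4 (2E)-3-methylhexa-2,5-dien-1-ol, via alkenyl(dimethyl)alane 2 (not isolated), via lithium alkenylaluminate 3 (not isolated)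
Conditions: Me3Al (2 equiv), Cp2ZrCl2 (0.25 equiv), CH2Cl2, 0 °C to rt; volatiles removed; n-BuLi, hexane–THF, 0 °C; (CH2O)n, rt; aq. NH4Cl
Reagents that add atoms: trimethylaluminium, C[Al](C)C; paraformaldehyde (as formaldehyde), C=O
Why: Negishi zirconium-catalysed carboalumination adds Me and Al syn across the terminal alkyne (methyl to the internal carbon, isolated alkene inert), and hydroxymethylation of the derived aluminate proceeds with retention, which fixes the E trisubstituted alkene needed for the chair transition state of step 4.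

**Step 2**
Reactants: 5 ethyl (3R)-4-chloro-3-hydroxybutanoate
Product: 7 ethyl (3S)-3-hydroxy-5-methylhex-5-enoate, via epoxy ester 6 (not isolated)
Conditions: isopropenylMgBr (3 equiv), CuBr·SMe2 (0.1 equiv), THF, −40 to 0 °C; aq. NH4Cl
Reagents that add atoms: isopropenylmagnesium bromide, CC(=C)[Mg]Br
Why: the magnesium alkoxide of the chlorohydrin closes to the epoxy ester, which the copper-catalysed Grignard opens at the unhindered terminal carbon (catalytic cuprate epoxide opening); the carbinol carbon is never touched, so its configuration is retained (the descriptor changes from R to S only through CIP priorities).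

**Step 3**
Reactants: 7 ethyl (3S)-3-hydroxy-5-methylhex-5-enoate; 4 (2E)-3-methylhexa-2,5-dien-1-ol
Product: 8 (2E)-3-methylhexa-2,5-dien-1-yl (3S)-3-hydroxy-5-methylhex-5-enoate
Conditions: Ti(OEt)4 (0.2 equiv), 4 (2 equiv, excess recovered), toluene, 100 °C, ethanol distilled off
Reagents that add atoms: none
Why: titanate-mediated transesterification is essentially neutral, tolerates the free β-hydroxyl without dehydration or retro-aldol cleavage and is driven by removal of ethanol; no stereocentre is involved.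

**Step 4**
Reactants: 8 (2E)-3-methylhexa-2,5-dien-1-yl (3S)-3-hydroxy-5-methylhex-5-enoate
Product: 10 (2S,3S)-3-hydroxy-5-methyl-2-[(3S)-3-methylhexa-1,5-dien-3-yl]hex-5-enoic acid, via dilithium alkoxide-enolate 9 (not isolated)
Conditions: LiN(iPr)2 (2.2 equiv), THF, −78 °C, 1 h; then 25 to 50 °C; aq. HCl (pH 3)
Reagents that add atoms: none
Why: dianionic Ireland–Claisen rearrangement: in the lithium-chelated alkoxide–enolate (enolate oxygen cis to C6) the allyl unit attacks the enolate face anti to the methallyl group on the chelate (Fráter–Seebach sense, 5,6-anti) through a chair transition state in which the E olefin places the allyl chain equatorial and the methyl axial, so quaternary C1 and C5 are set from C6 with the relative configuration that becomes the trans ring fusion.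

**Step 5**
Reactants: 10 (2S,3S)-3-hydroxy-5-methyl-2-[(3S)-3-methylhexa-1,5-dien-3-yl]hex-5-enoic acid
Product: 11 (2R,3S)-5-methyl-2-[(3S)-3-methylhexa-1,5-dien-3-yl]hex-5-ene-1,3-diol
Conditions: LiAlH4 (3 equiv), THF, 0 °C to reflux; NaOH/H2O work-up
Reagents that add atoms: none
Why: hydride reduction of the carboxylic acid to the primary alcohol leaves the isolated alkenes and all stereocentres untouched.

**Step 6**
Reactants: 11 (2R,3S)-5-methyl-2-[(3S)-3-methylhexa-1,5-dien-3-yl]hex-5-ene-1,3-diol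
Product: 12 (2R,3S)-5-methyl-2-[(3S)-3-methylhexa-1,5-dien-3-yl]-1,3-bis(triethylsilyloxy)hex-5-ene
Conditions: Et3SiCl (2.5 equiv), imidazole (5 equiv), DMAP (0.1 equiv), DMF, 0 °C to rt
Reagents that add atoms: chlorotriethylsilane, CC[Si](Cl)(CC)CC
Why: standard imidazole-promoted silylation protects both hydroxyls, so that the primary ether can later be oxidised selectively while the C6 oxygen stays masked.

**Step 7**
Reactants: 12 (2R,3S)-5-methyl-2-[(3S)-3-methylhexa-1,5-dien-3-yl]-1,3-bis(triethylsilyloxy)hex-5-ene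
Product: 13 (4S,5R,6S)-4-ethenyl-1,4-dimethyl-6-(triethylsilyloxy)-5-[(triethylsilyloxy)methyl]cyclohept-1-ene
Conditions: second-generation Grubbs catalyst RuCl2(=CHPh)(H2IMes)(PCy3) (5 mol %), CH2Cl2 (0.005 M), 40 °C
Reagents that add atoms: none
Why: ring-closing metathesis: the ruthenium carbene loads on the unhindered allyl terminus and closes on the 1,1-disubstituted methallyl alkene to the trisubstituted cycloheptene with loss of ethene, while the vinyl group on the quaternary carbon is too hindered to initiate and could only give a cyclobutene with the allyl carbene; no stereocentre is touched.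

**Step 8**
Reactants: 13 (4S,5R,6S)-4-ethenyl-1,4-dimethyl-6-(triethylsilyloxy)-5-[(triethylsilyloxy)methyl]cyclohept-1-ene
Product: 14 (1S,2S,7S)-2-ethenyl-2,5-dimethyl-7-(triethylsilyloxy)cyclohept-4-ene-1-carbaldehyde
Conditions: (COCl)2, DMSO, CH2Cl2, −78 to −30 °C; Et3N, −78 to 0 °C
Reagents that add atoms: none
Why: Swern oxidation cleaves and oxidises a primary triethylsilyl ether directly while the secondary one survives, giving the aldehyde at low temperature without epimerising C5 or eliminating the β-silyloxy group.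

**Step 9**
Reactants: 14 (1S,2S,7S)-2-ethenyl-2,5-dimethyl-7-(triethylsilyloxy)cyclohept-4-ene-1-carbaldehyde
Product: 15 (3aR,8S,8aS)-3a,6-dimethyl-8-(triethylsilyloxy)-3,3a,4,7,8,8a-hexahydroazulen-1(2H)-one
Conditions: [Rh(nbd)(dppe)]BF4 (5 mol %), H2 pre-activation then Ar, acetone, 25 °C
Reagents that add atoms: none
Why: rhodium-catalysed intramolecular alkene hydroacylation of a 4-pentenal (aldehyde C–H oxidative addition to cationic monovalent rhodium, anti-Markovnikov insertion of the vinyl group to a six-membered acyl rhodacycle, C–C reductive elimination) forms the C3–C4 bond; C1 and C5 are not touched, so the relationship set in step 4 becomes the trans ring fusion, and the quaternary C1 favours cyclisation and blocks alkene isomerisation.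

**Step 10**
Reactants: 15 (3aR,8S,8aS)-3a,6-dimethyl-8-(triethylsilyloxy)-3,3a,4,7,8,8a-hexahydroazulen-1(2H)-one
Product: 16 (1R,3aR,8S,8aS)-3a,6-dimethyl-1-(propan-2-yl)-8-(triethylsilyloxy)-1,2,3,3a,4,7,8,8a-octahydroazulen-1-ol
Conditions: iPrMgCl (3 equiv), anhydrous CeCl3 (3 equiv), THF, −78 to 0 °C; aq. NH4Cl
Reagents that add atoms: isopropylmagnesium chloride, CC(C)[Mg]Cl
Why: organocerium 1,2-addition (low basicity, so no enolisation or β-hydride reduction); the nucleophile enters from the α face, anti to the β-axial angular methyl that is 1,3 to the carbonyl on the cyclopentanone, giving the 4β-hydroxy-4α-isopropyl carbinol (4R).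

**Step 11**
Reactants: 16 (1R,3aR,8S,8aS)-3a,6-dimethyl-1-(propan-2-yl)-8-(triethylsilyloxy)-1,2,3,3a,4,7,8,8a-octahydroazulen-1-ol
Product: 17 (1R,3aR,8S,8aS)-3a,6-dimethyl-1-(propan-2-yl)-1,2,3,3a,4,7,8,8a-octahydroazulene-1,8-diol
Conditions: Bu4NF, THF, 0 °C to rt
Reagents that add atoms: none
Why: fluoride-mediated desilylation (Si–F bond formation) frees the secondary 6α-hydroxyl without affecting any stereocentre.

**Step 12**
Reactants: 17 (1R,3aR,8S,8aS)-3a,6-dimethyl-1-(propan-2-yl)-1,2,3,3a,4,7,8,8a-octahydroazulene-1,8-diol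
Product: 18 (1R,3aR,8R,8aS)-3a,6-dimethyl-1-(propan-2-yl)-1,2,3,3a,4,7,8,8a-octahydroazulene-1,8-diol
Conditions: 4CzIPN (2 mol %), quinuclidine (20 mol %), adamantane-1-thiol (50 mol %), Bu4N[4-ClC6H4CO2] (25 mol %), MeCN, 450 nm LEDs, 25 °C, Ar
Reagents that add atoms: none
Why: Proposed new method: photocatalytic hydrogen-atom-transfer epimerisation of the C6 carbinol of a hindered terpenoid 1,3-diol that carries a trisubstituted alkene, a substrate class on which this reactivity has not been shown; excited 4CzIPN oxidises quinuclidine to its radical cation, which (helped by benzoate hydrogen-bonding to the 6-OH) abstracts the hydridic axial C6–H, the only carbinol C–H present because C4 is tertiary, to give a planar α-hydroxy radical, and the bulky thiol returns a hydrogen atom to the α face because the β face is blocked by the syn-axial angular methyl, so material is funnelled to the 6β-alcohol (6R in daucane numbering), whose equatorial C6–H is stereoelectronically poorer for re-abstraction and whose hydroxyl is tied up in an internal hydrogen bond to the 4β-OH, while the thiyl radical is reduced by the photocatalyst radical anion and reprotonated to close both cycles; closest known reaction type: photoredox/quinuclidine/thiol-mediated site-selective epimerisation of secondary alcohols (equatorial-to-axial stereo-editing of sugars and cyclic diols).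

**Step 13**
Reactants: 18 (1R,3aR,8R,8aS)-3a,6-dimethyl-1-(propan-2-yl)-1,2,3,3a,4,7,8,8a-octahydroazulene-1,8-diol; 19 4-acetoxybenzoyl chloride
Product: 20 (3R,3aS,4R,8aR)-3-hydroxy-6,8a-dimethyl-3-(propan-2-yl)-1,2,3,3a,4,5,8,8a-octahydroazulen-4-yl 4-acetoxybenzoate
Conditions: Et3N (3 equiv), DMAP (0.3 equiv), CH2Cl2, 0 to 40 °C
Reagents that add atoms: none
Why: DMAP-catalysed acylation (nucleophilic catalysis) occurs only at the secondary 6β-hydroxyl because the tertiary 4-hydroxyl is inert, and O-acylation retains the configuration at C6.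

**Step 14**
Reactants: 20 (3R,3aS,4R,8aR)-3-hydroxy-6,8a-dimethyl-3-(propan-2-yl)-1,2,3,3a,4,5,8,8a-octahydroazulen-4-yl 4-acetoxybenzoate
Product: 21 (1R,4R,5S,6R,8R,9S)-8,9-epoxy-4-hydroxydaucan-6-yl 4-acetoxybenzoate
Conditions: mCPBA (1.3 equiv), NaHCO3, CH2Cl2, 0 °C
Reagents that add atoms: 3-chloroperbenzoic acid, O=C(OO)c1cccc(Cl)c1
Why: Prilezhaev epoxidation; the peracid approaches the trisubstituted alkene from the α face because the β face is screened by the axial angular methyl and the axial 6β-aroyloxy group, which gives the 8R,9S (α) epoxide.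

**Step 15**
Reactants: 21 (1R,4R,5S,6R,8R,9S)-8,9-epoxy-4-hydroxydaucan-6-yl 4-acetoxybenzoate
Product: 22 (1R,4R,5S,6R,8R,9S)-8,9-epoxy-4-hydroxydaucan-6-yl 4-hydroxybenzoate
Conditions: K2CO3 (0.2 equiv), MeOH, 0 °C
Reagents that add atoms: none
Why: methanolysis of the aryl acetate (transesterification) is far faster than cleavage of the hindered secondary benzoate, which is further deactivated once the phenoxide forms, and the epoxide and all stereocentres are untouched.

**Compound list**
1 | pent-1-en-4-yne | C#CCC=C | starting material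
2 | dimethyl[(1E)-2-methylpenta-1,4-dien-1-yl]alane (formed in the flask) | C=CC/C(C)=C/[Al](C)C | intermediate
3 | lithium butyl(dimethyl)[(1E)-2-methylpenta-1,4-dien-1-yl]aluminate (formed in the flask) | [Li+].C=CC/C(C)=C/[Al-](C)(C)CCCC | intermediate
4 | (2E)-3-methylhexa-2,5-dien-1-ol | C=CC/C(C)=C/CO | intermediate
5 | ethyl (3R)-4-chloro-3-hydroxybutanoate | CCOC(=O)C[C@@H](O)CCl | starting material
6 | ethyl 2-[(2R)-oxiran-2-yl]acetate (formed in the flask) | CCOC(=O)C[C@@H]1CO1 | intermediate
7 | ethyl (3S)-3-hydroxy-5-methylhex-5-enoate | CCOC(=O)C[C@@H](O)CC(C)=C | intermediate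
8 | (2E)-3-methylhexa-2,5-dien-1-yl (3S)-3-hydroxy-5-methylhex-5-enoate | C=CC/C(C)=C/COC(=O)C[C@@H](O)CC(C)=C | intermediate
9 | dilithium alkoxide–enolate of 8 (chelated; enolate oxygen cis to the 3S carbinol carbon; formed in the flask) | C=CC/C(C)=C/CO/C([O-])=C/[C@@H]([O-])CC(C)=C.[Li+].[Li+] | intermediate
10 | (2S,3S)-3-hydroxy-5-methyl-2-[(3S)-3-methylhexa-1,5-dien-3-yl]hex-5-enoic acid | OC(=O)[C@H]([C@@H](O)CC(C)=C)[C@](C)(C=C)CC=C | intermediate
11 | (2R,3S)-5-methyl-2-[(3S)-3-methylhexa-1,5-dien-3-yl]hex-5-ene-1,3-diol | OC[C@H]([C@@H](O)CC(C)=C)[C@](C)(C=C)CC=C | intermediate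
12 | (2R,3S)-5-methyl-2-[(3S)-3-methylhexa-1,5-dien-3-yl]-1,3-bis(triethylsilyloxy)hex-5-ene | CC[Si](CC)(CC)OC[C@H]([C@@H](O[Si](CC)(CC)CC)CC(C)=C)[C@](C)(C=C)CC=C | intermediate
13 | (4S,5R,6S)-4-ethenyl-1,4-dimethyl-6-(triethylsilyloxy)-5-[(triethylsilyloxy)methyl]cyclohept-1-ene | C=C[C@]1(C)CC=C(C)C[C@H](O[Si](CC)(CC)CC)[C@H]1CO[Si](CC)(CC)CC | intermediate
14 | (1S,2S,7S)-2-ethenyl-2,5-dimethyl-7-(triethylsilyloxy)cyclohept-4-ene-1-carbaldehyde | C=C[C@]1(C)CC=C(C)C[C@H](O[Si](CC)(CC)CC)[C@H]1C=O | intermediate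
15 | (3aR,8S,8aS)-3a,6-dimethyl-8-(triethylsilyloxy)-3,3a,4,7,8,8a-hexahydroazulen-1(2H)-one (trans-fused) | O=C1CC[C@]2(C)CC=C(C)C[C@H](O[Si](CC)(CC)CC)[C@H]21 | intermediate
16 | (1R,3aR,8S,8aS)-3a,6-dimethyl-1-(propan-2-yl)-8-(triethylsilyloxy)-1,2,3,3a,4,7,8,8a-octahydroazulen-1-ol | CC(C)[C@]1(O)CC[C@]2(C)CC=C(C)C[C@H](O[Si](CC)(CC)CC)[C@H]21 | intermediate
17 | (1R,3aR,8S,8aS)-3a,6-dimethyl-1-(propan-2-yl)-1,2,3,3a,4,7,8,8a-octahydroazulene-1,8-diol (dauc-8-ene-4β,6α-diol) | CC(C)[C@]1(O)CC[C@]2(C)CC=C(C)C[C@H](O)[C@H]21 | intermediate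
18 | (1R,3aR,8R,8aS)-3a,6-dimethyl-1-(propan-2-yl)-1,2,3,3a,4,7,8,8a-octahydroazulene-1,8-diol (dauc-8-ene-4β,6β-diol) | CC(C)[C@]1(O)CC[C@]2(C)CC=C(C)C[C@@H](O)[C@H]21 | intermediate
19 | 4-acetoxybenzoyl chloride | CC(=O)Oc1ccc(cc1)C(Cl)=O | starting material
20 | (3R,3aS,4R,8aR)-3-hydroxy-6,8a-dimethyl-3-(propan-2-yl)-1,2,3,3a,4,5,8,8a-octahydroazulen-4-yl 4-acetoxybenzoate | CC(C)[C@]1(O)CC[C@]2(C)CC=C(C)C[C@@H](OC(=O)c3ccc(OC(C)=O)cc3)[C@H]21 | intermediate
21 | (1R,4R,5S,6R,8R,9S)-8,9-epoxy-4-hydroxydaucan-6-yl 4-acetoxybenzoate (daucane numbering; α-epoxide) | CC(C)[C@]1(O)CC[C@]2(C)C[C@@H]3O[C@]3(C)C[C@@H](OC(=O)c3ccc(OC(C)=O)cc3)[C@H]21 | intermediate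
22 | (1R,4R,5S,6R,8R,9S)-8,9-epoxy-4-hydroxydaucan-6-yl 4-hydroxybenzoate (CNP0163817.3) | CC(C)[C@]1(O)CC[C@]2(C)C[C@@H]3O[C@]3(C)C[C@@H](OC(=O)c3ccc(O)cc3)[C@H]21 | target

**Step count and risk**
Total step count: 15. Longest linear sequence: 14 steps (steps 2 to 15, from compound 5); step 1 is a one-step side branch.

The three steps most likely to fail are steps 9, 10 and 12.

Step 9 (hydroacylation of a crowded α-branched aldehyde with a β-quaternary carbon; decarbonylation or slow turnover are the dangers). The fallback builds the C3–C4 bond by a Barbier cyclisation instead; it sets out from 13 and comes back to the route at 15. Hydroboration of 13 with 9-BBN (THF, 60 °C; then NaOH/H2O2) touches only the monosubstituted vinyl group and gives the primary alcohol 2-[(1S,6S,7R)-1,4-dimethyl-6-(triethylsilyloxy)-7-[(triethylsilyloxy)methyl]cyclohept-3-en-1-yl]ethan-1-ol F1. Iodine, PPh3 and imidazole convert it into the iodide [(1R,2S,7S)-2-(2-iodoethyl)-2,5-dimethyl-7-(triethylsilyloxy)cyclohept-4-en-1-yl]methoxy(triethyl)silane F2. Swern oxidation, again selective for the primary silyl ether, gives the iodo aldehyde (1S,2S,7S)-2-(2-iodoethyl)-2,5-dimethyl-7-(triethylsilyloxy)cyclohept-4-ene-1-carbaldehyde F3. SmI2 (samarium diiodide, THF–HMPA, 0 °C) closes the ring to the cyclopentanol (3aR,8S,8aR)-3a,6-dimethyl-8-(triethylsilyloxy)-1,2,3,3a,4,7,8,8a-octahydroazulen-1-ol F4, formed as a mixture of carbinol epimers that does not matter. Dess–Martin oxidation of this alcohol gives ketone 15.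

Step 10 (a secondary organometallic adding to a hindered, enolisable ketone; reduction, enolisation or imperfect facial control are the dangers). The fallback uses a smaller sp2 nucleophile followed by a selective reduction; it sets out from 15 and comes back at 16. IsopropenylMgBr/CeCl3 (THF, −78 °C) adds from the same α face to give the isopropenyl carbinol (1S,3aR,8S,8aS)-3a,6-dimethyl-1-(prop-1-en-2-yl)-8-(triethylsilyloxy)-1,2,3,3a,4,7,8,8a-octahydroazulen-1-ol F5. Its 1,1-disubstituted alkene is then reduced in preference to the trisubstituted ring alkene with H2 and RhCl(PPh3)3 (benzene–EtOH), or with diimide from 2-nitrobenzenesulfonyl hydrazide and Et3N, which gives 16.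

Step 12 (the proposed new step; abstraction of the syn-axial 6β-H may be slow, and thiyl addition or allylic hydrogen abstraction at C8=C9 may compete). The fallback is known oxidation–reduction chemistry; it sets out from 17 and comes back at 18. Dess–Martin periodinane (NaHCO3, CH2Cl2, 0 °C) oxidises the only secondary alcohol to the β-hydroxy ketone (1R,4R,5R)-4β-hydroxydauc-8-en-6-one F6. Chelation-controlled reduction (Et2BOMe, then NaBH4, THF–MeOH, −78 °C; Narasaka–Prasad conditions) ties the 4β-oxygen and the ketone into a boron chelate on the β face, so hydride arrives from the α face, anti to the angular methyl, and gives the syn-1,3-diol 18.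

**Further compounds**
F1 | step 9 | 2-[(1S,6S,7R)-1,4-dimethyl-6-(triethylsilyloxy)-7-[(triethylsilyloxy)methyl]cyclohept-3-en-1-yl]ethan-1-ol | OCC[C@]1(C)CC=C(C)C[C@H](O[Si](CC)(CC)CC)[C@H]1CO[Si](CC)(CC)CC
F2 | step 9 | [(1R,2S,7S)-2-(2-iodoethyl)-2,5-dimethyl-7-(triethylsilyloxy)cyclohept-4-en-1-yl]methoxy(triethyl)silane | ICC[C@]1(C)CC=C(C)C[C@H](O[Si](CC)(CC)CC)[C@H]1CO[Si](CC)(CC)CC
F3 | step 9 | (1S,2S,7S)-2-(2-iodoethyl)-2,5-dimethyl-7-(triethylsilyloxy)cyclohept-4-ene-1-carbaldehyde | ICC[C@]1(C)CC=C(C)C[C@H](O[Si](CC)(CC)CC)[C@H]1C=O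
F4 | step 9 | (3aR,8S,8aR)-3a,6-dimethyl-8-(triethylsilyloxy)-1,2,3,3a,4,7,8,8a-octahydroazulen-1-ol (mixture of epimers at the carbinol carbon) | OC1CC[C@]2(C)CC=C(C)C[C@H](O[Si](CC)(CC)CC)[C@H]21
F5 | step 10 | (1S,3aR,8S,8aS)-3a,6-dimethyl-1-(prop-1-en-2-yl)-8-(triethylsilyloxy)-1,2,3,3a,4,7,8,8a-octahydroazulen-1-ol | C=C(C)[C@]1(O)CC[C@]2(C)CC=C(C)C[C@H](O[Si](CC)(CC)CC)[C@H]21
F6 | step 12 | (1R,4R,5R)-4β-hydroxydauc-8-en-6-one (daucane numbering) | CC(C)[C@]1(O)CC[C@]2(C)CC=C(C)CC(=O)[C@H]21
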